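Numbering follows geranyllinalool: vinyl C1=C2; oxane O, C3–C7 (Br on C6); linker C8–C9; carbocycle C10–C15 (C11 carbinol, C14 CHBr, C15 CMe2). Enabling feature: the oxane has two fully substituted ether carbons, C3 and C7, whose exocyclic carbons C2 and C8 are cis, so C2 and C8 can be tied into a temporary etheno bridge (five-membered ring O, C3, C2, C8, C7).
Retrosynthetic cuts: C6–Br and C14–Br (each from an alcohol with inversion); C9–C10 plus one C15–CH3 (conjugate addition/enolate methylation); C8–C9 (C9 put on the C7 vinyl group by tethered metathesis); C1 and the bridge C2=C8 (ethenolysis); C2–C3 and C7–C8 ([5+2] cycloaddition).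
Forward: the oxane is made first, inside an 8-oxabicyclo[3.2.1]octadienone (oxidopyrylium plus phenyl vinyl sulfoxide). The bridge is then opened to two cis vinyl groups, and a boron tether on O6 turns only the C7 vinyl group into the C8–C9 Grignard arm. This arm is joined at C9–C10 to a carbocycle preformed from (S)-linalool.
Stereochemistry: C3/C7 cis from the bridge; C6 by exo hydride attack, later inverted by bromide; absolute configuration of the oxane by lipase resolution; C11 from (S)-linalool; C10 by alkoxide-directed delivery cis to the C11 oxygen; C14 by equatorial hydride attack, later inverted by bromide.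

Key step: step 4

Assumption: the lipase is taken to follow Kazlauskas' rule (the carbinol flanked by the quaternary bridgehead reacts slowly in the (1S,2S,5S) series); if the preference is the reverse, the acetate is carried on after methanolysis. (S)-(+)-linalool is taken as a commercial chiral starting material.

Step 1
Reactants: 1 2-acetyl-5-methylfuran
Product: 2 1-(5-methylfuran-2-yl)ethan-1-ol (racemic)
Conditions: NaBH4, MeOH, 0 °C
Reagents that add atoms: none
Why: Borohydride 1,2-reduction of the aryl ketone gives the racemic furyl carbinol, whose stereocentre is erased again in step 4.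

Step 2
Reactants: 2 1-(5-methylfuran-2-yl)ethan-1-ol
Product: 3 6-hydroxy-2,6-dimethyl-2H-pyran-3(6H)-one (diastereomer mixture)
Conditions: NBS, NaHCO3, THF/H2O, 0 °C
Reagents that add atoms: water, O
Why: Achmatowicz rearrangement, in which bromonium-mediated oxidation of the furan in water gives the ene-dione that closes onto the carbinol oxygen as the pyranone hemiketal (both centres are inconsequential).

Step 3
Reactants: 3 6-hydroxy-2,6-dimethyl-2H-pyran-3(6H)-one
Product: 4 6-acetoxy-2,6-dimethyl-2H-pyran-3(6H)-one (diastereomer mixture)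
Conditions: Ac2O, pyridine, DMAP (cat.), CH2Cl2, 0 °C → rt
Reagents that add atoms: acetic anhydride, CC(=O)OC(C)=O
Why: DMAP-catalysed acylation of the tertiary anomeric hydroxyl installs the leaving group needed for ylide formation.

Step 4
Reactants: 4 6-acetoxy-2,6-dimethyl-2H-pyran-3(6H)-one; 5 phenyl vinyl sulfoxide
Product: 8 (1S,5R)-1,5-dimethyl-8-oxabicyclo[3.2.1]octa-3,6-dien-2-one (racemate), via oxidopyrylium ylide 6 (not isolated), via sulfinyl cycloadduct 7 (not isolated)
Conditions: 5 (4 equiv), Et3N, MeCN, 60 °C; then toluene, 110 °C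
Reagents that add atoms: none
Why: Triethylamine removes the proton next to the ketone and acetate leaves from the other ring terminus, giving the planar 2,6-dimethyl-3-oxidopyrylium 6, which adds the vinyl sulfoxide across its two methyl-bearing termini in a concerted, suprafacial six-electron [5+2] cycloaddition (oxidopyrylium–alkene cycloaddition) that forms C2–C3 and C7–C8. This closes the five-membered ring O–C3–C2–C8–C7 (and with it the seven-membered carbocycle) by simultaneous two-bond formation on one face of the pyranone, the only ring closure of the step. The two new stereocentres, the bridgeheads C3 and C7, are fixed cis by the geometry of the bridge itself, so no facial or endo/exo control is needed and the product is racemic. All regio- and stereoisomers of adduct 7 converge, because thermal syn elimination (Ei) of benzenesulfenic acid can only run toward the bridge CH2 (both bridgeheads are quaternary) and leaves the same etheno bridge, the sulfoxide thus serving as an ethyne equivalent. The selectivity that is needed is cycloaddition over ylide dimerisation, which is secured by generating the ylide slowly in the presence of excess dipolarophile.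

Step 5
Reactants: 8 (1S,5R)-1,5-dimethyl-8-oxabicyclo[3.2.1]octa-3,6-dien-2-one (racemate)
Product: 9 (1S,5S)-1,5-dimethyl-8-oxabicyclo[3.2.1]oct-6-en-2-one (racemate)
Conditions: Cu(OAc)2·H2O (5 mol%), 1,2-bis(diphenylphosphino)benzene (5 mol%), (EtO)2MeSiH, t-BuOH, toluene, rt
Reagents that add atoms: none
Why: Copper hydride catalysed conjugate reduction (Stryker-type 1,4-hydride delivery) should saturate only the polarised enone C4=C5, the unactivated etheno bridge being inert to the phosphine-ligated hydride, and no stereocentre is formed.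

Step 6
Reactants: 9 (1S,5S)-1,5-dimethyl-8-oxabicyclo[3.2.1]oct-6-en-2-one (racemate)
Product: 10 rac-(1S,2S,5S)-1,5-dimethyl-8-oxabicyclo[3.2.1]oct-6-en-2-ol (2-endo alcohol)
Conditions: NaBH4, MeOH, −20 °C
Reagents that add atoms: none
Why: Borohydride reduction in which hydride attacks C6 from the exo face (the side of the oxygen bridge, axial attack on the oxane chair) because the endo face is screened by the etheno bridge, so the hydroxyl should come out endo, cis to C8.

Step 7
Reactants: 10 rac-(1S,2S,5S)-1,5-dimethyl-8-oxabicyclo[3.2.1]oct-6-en-2-ol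
Product: 11 (1S,2S,5S)-1,5-dimethyl-8-oxabicyclo[3.2.1]oct-6-en-2-ol (single enantiomer)
Conditions: Candida antarctica lipase B (immobilised), vinyl acetate, MTBE, 35 °C, stopped just past half conversion
Reagents that add atoms: none
Why: Lipase-catalysed kinetic resolution by enantioselective transesterification, in which by Kazlauskas' rule the (1R,2R,5R) alcohol is acetylated and the wanted (1S,2S,5S) alcohol is recovered unchanged.

Step 8
Reactants: 11 (1S,2S,5S)-1,5-dimethyl-8-oxabicyclo[3.2.1]oct-6-en-2-ol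
Product: 12 (2S,3S,6S)-2,6-diethenyl-2,6-dimethyloxan-3-ol
Conditions: second-generation Hoveyda–Grubbs catalyst (5 mol%), ethene (1 atm), CH2Cl2, 40 °C
Reagents that add atoms: ethene, C=C
Why: Ring-opening cross-metathesis with ethene (ethenolysis) is driven by release of the strain of the bicyclic alkene and turns C2=C8 into the two cis vinyl groups on C3 and C7 without touching a stereocentre.

Step 9
Reactants: 12 (2S,3S,6S)-2,6-diethenyl-2,6-dimethyloxan-3-ol
Product: 15 (3aS,5S,7aS)-5-ethenyl-3a,5-dimethylhexahydro-2H-furo[3,2-b]pyran-2-ol (anomer mixture), via mixed vinylboronate 13 (not isolated), via cyclic alkenylboronate 14 (not isolated)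
Conditions: CH2=CHB(OBu)2, CH2Cl2, rt; second-generation Hoveyda–Grubbs catalyst (10 mol%), toluene, 60 °C; then NaBO3·4H2O, THF/H2O, rt
Reagents that add atoms: dibutyl vinylboronate, C=CB(OCCCC)OCCCC; sodium perborate, [Na+].[Na+].O[B-]1(O)OO[B-](O)(O)OO1
Why: Boron-tethered ring-closing metathesis, in which transesterification hangs a vinylboronate on O6 and only the C7 vinyl group can close a six-membered ring with it (C8=C9, C9 from the boronate, the old terminal CH2 leaving as ethene), after which perborate oxidation of the alkenyl C–B bond gives the C9 aldehyde that closes on O6 as the lactol (anomers of no consequence), so the C3 vinyl group is never touched.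

Step 10
Reactants: 15 (3aS,5S,7aS)-5-ethenyl-3a,5-dimethylhexahydro-2H-furo[3,2-b]pyran-2-ol
Product: 16 (2S,3S,6S)-6-ethenyl-2-(2-hydroxyethyl)-2,6-dimethyloxan-3-ol
Conditions: NaBH4, MeOH, 0 °C
Reagents that add atoms: none
Why: Borohydride reduction of the open hydroxy aldehyde form of the lactol gives the 1,4-diol.

Step 11
Reactants: 16 (2S,3S,6S)-6-ethenyl-2-(2-hydroxyethyl)-2,6-dimethyloxan-3-ol
Product: 17 (2S,3S,6S)-3-{[tert-butyl(dimethyl)silyl]oxy}-2-(2-{[tert-butyl(dimethyl)silyl]oxy}ethyl)-6-ethenyl-2,6-dimethyloxane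
Conditions: TBSOTf (2.5 equiv), 2,6-lutidine, CH2Cl2, −78 → 0 °C
Reagents that add atoms: tert-butyldimethylsilyl triflate, CC(C)(C)[Si](C)(C)OS(=O)(=O)C(F)(F)F
Why: Exhaustive silylation with the silyl triflate protects both hydroxyls, the secondary one beside the quaternary C7 requiring the triflate.

Step 12
Reactants: 17 (2S,3S,6S)-3-{[tert-butyl(dimethyl)silyl]oxy}-2-(2-{[tert-butyl(dimethyl)silyl]oxy}ethyl)-6-ethenyl-2,6-dimethyloxane
Product: 18 {[(2S,3S,6S)-2-(2-bromoethyl)-6-ethenyl-2,6-dimethyloxan-3-yl]oxy}(tert-butyl)dimethylsilane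
Conditions: Ph3PBr2, CH2Cl2, 0 °C → rt
Reagents that add atoms: dibromotriphenylphosphorane, BrP(Br)(c1ccccc1)(c1ccccc1)c1ccccc1
Why: Dibromotriphenylphosphorane converts the unhindered primary silyl ether directly into the bromide (phosphonium activation of the ether oxygen, SN2 by bromide) and leaves the hindered secondary silyl ether in place, which avoids a free 1,4-diol monohalide that would close to an oxolane.

Step 13
Reactants: 19 (S)-(+)-linalool
Product: 20 (5S)-5-ethenyl-5-methyloxolan-2-ol (anomer mixture)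
Conditions: O3, CH2Cl2, −78 °C, Sudan III end point; then PPh3, −78 °C → rt
Reagents that add atoms: ozone, [O-][O+]=O
Why: Ozonolysis cleaves the electron-rich trisubstituted alkene much faster than the vinyl group on the carbinol carbon, and the resulting hydroxy aldehyde closes to the lactol with the carbinol centre untouched.

Step 14
Reactants: 20 (5S)-5-ethenyl-5-methyloxolan-2-ol
Product: 21 (6S)-2,6-dimethylocta-1,7-diene-3,6-diol (C3 epimer mixture)
Conditions: CH2=C(CH3)MgBr (2.5 equiv), THF, 0 °C → rt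
Reagents that add atoms: isopropenylmagnesium bromide, C=C(C)[Mg]Br
Why: Grignard addition to the aldehyde form of the lactol (one equivalent is spent on the hydroxyl) gives the allylic alcohol as an epimer mixture that is removed by the oxidation in step 16.

Step 15
Reactants: 21 (6S)-2,6-dimethylocta-1,7-diene-3,6-diol
Product: 22 (4S)-2,4-dimethylcyclohex-2-ene-1,4-diol (C1 epimer mixture)
Conditions: second-generation Grubbs catalyst (3 mol%), CH2Cl2, 40 °C
Reagents that add atoms: none
Why: Ring-closing metathesis of the vinyl carbinol onto the 1,1-disubstituted alkene closes the cyclohexene with loss of ethene and creates no new stereocentre.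

Step 16
Reactants: 22 (4S)-2,4-dimethylcyclohex-2-ene-1,4-diol
Product: 23 (4S)-4-hydroxy-2,4-dimethylcyclohex-2-en-1-one
Conditions: MnO2, CH2Cl2, rt
Reagents that add atoms: none
Why: Manganese dioxide oxidises the secondary allylic alcohol selectively and leaves the tertiary one, so the epimer mixture converges on one enantiomerically defined 4-hydroxy enone.

Step 17
Reactants: 18 {[(2S,3S,6S)-2-(2-bromoethyl)-6-ethenyl-2,6-dimethyloxan-3-yl]oxy}(tert-butyl)dimethylsilane; 23 (4S)-4-hydroxy-2,4-dimethylcyclohex-2-en-1-one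
Product: 27 (3R,4S)-3-{2-[(2S,3S,6S)-3-{[tert-butyl(dimethyl)silyl]oxy}-6-ethenyl-2,6-dimethyloxan-2-yl]ethyl}-4-hydroxy-2,2,4-trimethylcyclohexan-1-one, via Grignard reagent 24 (not isolated), via magnesium alkoxide 25 (not isolated), via magnesium enolate 26 (not isolated)
Conditions: 18, Mg, THF, 40 °C; 23, t-BuMgCl, THF, −78 °C; combined, −78 → −20 °C; then MeI, DMPU, −20 °C → rt
Reagents that add atoms: iodomethane, CI
Why: Alkoxide-directed conjugate addition of a Grignard reagent to a 4-oxido enone, in which the magnesium alkoxide on C11 binds the reagent and delivers C9 to C10 on its own face so that the chain comes out cis to the hydroxyl, followed by C-methylation of the regiodefined enolate at C15 to complete the gem-dimethyl group.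

Step 18
Reactants: 27 (3R,4S)-3-{2-[(2S,3S,6S)-3-{[tert-butyl(dimethyl)silyl]oxy}-6-ethenyl-2,6-dimethyloxan-2-yl]ethyl}-4-hydroxy-2,2,4-trimethylcyclohexan-1-one
Product: 28 (3R,4S)-3-{2-[(2S,3S,6S)-3-{[tert-butyl(dimethyl)silyl]oxy}-6-ethenyl-2,6-dimethyloxan-2-yl]ethyl}-2,2,4-trimethyl-4-[(triethylsilyl)oxy]cyclohexan-1-one
Conditions: TESOTf, 2,6-lutidine, CH2Cl2, −78 °C
Reagents that add atoms: triethylsilyl triflate, CC[Si](CC)(CC)OS(=O)(=O)C(F)(F)F
Why: Silyl triflate silylation masks the axial tertiary hydroxyl, which would otherwise be placed to attack C14 across the ring (oxygen-bridge formation) during the later displacement.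

Step 19
Reactants: 28 (3R,4S)-3-{2-[(2S,3S,6S)-3-{[tert-butyl(dimethyl)silyl]oxy}-6-ethenyl-2,6-dimethyloxan-2-yl]ethyl}-2,2,4-trimethyl-4-[(triethylsilyl)oxy]cyclohexan-1-one
Product: 29 (1S,3R,4S)-3-{2-[(2S,3S,6S)-3-{[tert-butyl(dimethyl)silyl]oxy}-6-ethenyl-2,6-dimethyloxan-2-yl]ethyl}-2,2,4-trimethyl-4-[(triethylsilyl)oxy]cyclohexan-1-ol
Conditions: LiBH(s-Bu)3, THF, −78 → 0 °C
Reagents that add atoms: none
Why: The bulky trialkylborohydride attacks the ketone beside the gem-dimethyl group from the equatorial side and should give the axial C14 alcohol, trans to the equatorial chain on C10.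

Step 20
Reactants: 29 (1S,3R,4S)-3-{2-[(2S,3S,6S)-3-{[tert-butyl(dimethyl)silyl]oxy}-6-ethenyl-2,6-dimethyloxan-2-yl]ethyl}-2,2,4-trimethyl-4-[(triethylsilyl)oxy]cyclohexan-1-ol
Product: 30 tert-butyl{[(2S,3S,6S)-2-{2-[(1R,3R,6S)-3-bromo-2,2,6-trimethyl-6-[(triethylsilyl)oxy]cyclohexyl]ethyl}-6-ethenyl-2,6-dimethyloxan-3-yl]oxy}dimethylsilane
Conditions: CBr4, PPh3, CH2Cl2, 0 °C → rt
Reagents that add atoms: carbon tetrabromide, BrC(Br)(Br)Br
Why: Appel bromination, an SN2 displacement of the axial oxyphosphonium group with inversion that is known for axial alcohols next to a gem-dimethyl group, places bromine equatorial at C14 and cis to the chain.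

Step 21
Reactants: 30 tert-butyl{[(2S,3S,6S)-2-{2-[(1R,3R,6S)-3-bromo-2,2,6-trimethyl-6-[(triethylsilyl)oxy]cyclohexyl]ethyl}-6-ethenyl-2,6-dimethyloxan-3-yl]oxy}dimethylsilane
Product: 31 (1S,2R,4R)-4-bromo-2-{2-[(2S,3S,6S)-6-ethenyl-3-hydroxy-2,6-dimethyloxan-2-yl]ethyl}-1,3,3-trimethylcyclohexan-1-ol
Conditions: HF·pyridine, pyridine, THF, 0 °C → rt
Reagents that add atoms: none
Why: Fluoride cleavage of both silyl ethers under buffered, non-ionising conditions should spare the equatorial secondary bromide and the tertiary allylic ether of the oxane.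

Step 22
Reactants: 31 (1S,2R,4R)-4-bromo-2-{2-[(2S,3S,6S)-6-ethenyl-3-hydroxy-2,6-dimethyloxan-2-yl]ethyl}-1,3,3-trimethylcyclohexan-1-ol
Product: 32 (1S,2R,4R)-4-bromo-2-{2-[(2S,3R,6S)-3-bromo-6-ethenyl-2,6-dimethyloxan-2-yl]ethyl}-1,3,3-trimethylcyclohexan-1-ol (CNP0244533.1)
Conditions: CBr4, P(n-Oct)3, toluene, 70 °C
Reagents that add atoms: carbon tetrabromide, BrC(Br)(Br)Br
Why: Appel-type bromination with the more nucleophilic trioctylphosphine should convert the C6 hydroxyl by SN2 inversion into the bromide cis to the C7 methyl group, the tertiary hydroxyl being too hindered to be activated.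

Compound list
1 | 2-acetyl-5-methylfuran | CC(=O)c1ccc(C)o1 | starting material
2 | 1-(5-methylfuran-2-yl)ethan-1-ol (racemic) | CC(O)c1ccc(C)o1 | intermediate
3 | 6-hydroxy-2,6-dimethyl-2H-pyran-3(6H)-one (diastereomer mixture) | CC1OC(C)(O)C=CC1=O | intermediate
4 | 6-acetoxy-2,6-dimethyl-2H-pyran-3(6H)-one (diastereomer mixture) | CC1OC(C)(OC(C)=O)C=CC1=O | intermediate
5 | phenyl vinyl sulfoxide (racemic) | C=CS(=O)c1ccccc1 | starting material
6 | 2,6-dimethyl-3-oxidopyrylium (2,6-dimethylpyrylium-3-olate; not isolated) | Cc1ccc([O-])c(C)[o+]1 | intermediate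
7 | 1,5-dimethyl-6-(phenylsulfinyl)-8-oxabicyclo[3.2.1]oct-3-en-2-one (regio- and stereoisomer mixture, one regioisomer drawn; not isolated) | CC12OC(C)(C=CC1=O)C(S(=O)c1ccccc1)C2 | intermediate
8 | (1S,5R)-1,5-dimethyl-8-oxabicyclo[3.2.1]octa-3,6-dien-2-one (formed as the racemate; the enantiomer carried on is drawn) | C2=C[C@]1(C)C=CC(=O)[C@@]2(C)O1 | intermediate
9 | (1S,5S)-1,5-dimethyl-8-oxabicyclo[3.2.1]oct-6-en-2-one (racemate; same enantiomer drawn) | C2=C[C@]1(C)CCC(=O)[C@@]2(C)O1 | intermediate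
10 | rac-(1S,2S,5S)-1,5-dimethyl-8-oxabicyclo[3.2.1]oct-6-en-2-ol (2-endo alcohol, racemate; same enantiomer drawn) | C2=C[C@]1(C)CC[C@H](O)[C@@]2(C)O1 | intermediate
11 | (1S,2S,5S)-1,5-dimethyl-8-oxabicyclo[3.2.1]oct-6-en-2-ol (single enantiomer) | C2=C[C@]1(C)CC[C@H](O)[C@@]2(C)O1 | intermediate
12 | (2S,3S,6S)-2,6-diethenyl-2,6-dimethyloxan-3-ol | C=C[C@]1(C)CC[C@H](O)[C@](C)(C=C)O1 | intermediate
13 | butyl (2S,3S,6S)-2,6-diethenyl-2,6-dimethyloxan-3-yl ethenylboronate (mixed boronate; not isolated) | C=C[C@]1(C)CC[C@H](OB(OCCCC)C=C)[C@](C)(C=C)O1 | intermediate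
14 | cis-fused cyclic alkenylboronate: 2-butoxy-3,6-dihydro-2H-1,2-oxaborinine ring O6–B–C9=C8–C7 on the (S,S,S) oxane (not isolated) | C=C[C@]1(C)CC[C@@H]2OB(OCCCC)C=C[C@]2(C)O1 | intermediate
15 | (3aS,5S,7aS)-5-ethenyl-3a,5-dimethylhexahydro-2H-furo[3,2-b]pyran-2-ol (cis-fused lactol, anomer mixture) | C=C[C@]1(C)CC[C@@H]2OC(O)C[C@]2(C)O1 | intermediate
16 | (2S,3S,6S)-6-ethenyl-2-(2-hydroxyethyl)-2,6-dimethyloxan-3-ol | C=C[C@]1(C)CC[C@H](O)[C@](C)(CCO)O1 | intermediate
17 | (2S,3S,6S)-3-{[tert-butyl(dimethyl)silyl]oxy}-2-(2-{[tert-butyl(dimethyl)silyl]oxy}ethyl)-6-ethenyl-2,6-dimethyloxane | C=C[C@]1(C)CC[C@H](O[Si](C)(C)C(C)(C)C)[C@](C)(CCO[Si](C)(C)C(C)(C)C)O1 | intermediate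
18 | {[(2S,3S,6S)-2-(2-bromoethyl)-6-ethenyl-2,6-dimethyloxan-3-yl]oxy}(tert-butyl)dimethylsilane | C=C[C@]1(C)CC[C@H](O[Si](C)(C)C(C)(C)C)[C@](C)(CCBr)O1 | intermediate
19 | (S)-(+)-linalool, (3S)-3,7-dimethylocta-1,6-dien-3-ol | C=C[C@@](C)(O)CCC=C(C)C | starting material
20 | (5S)-5-ethenyl-5-methyloxolan-2-ol (anomer mixture) | C=C[C@]1(C)CCC(O)O1 | intermediate
21 | (6S)-2,6-dimethylocta-1,7-diene-3,6-diol (C3 epimer mixture) | C=C[C@@](C)(O)CCC(O)C(C)=C | intermediate
22 | (4S)-2,4-dimethylcyclohex-2-ene-1,4-diol (C1 epimer mixture) | OC1CC[C@](C)(O)C=C1C | intermediate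
23 | (4S)-4-hydroxy-2,4-dimethylcyclohex-2-en-1-one | O=C1CC[C@](C)(O)C=C1C | intermediate
24 | {2-[(2S,3S,6S)-3-{[tert-butyl(dimethyl)silyl]oxy}-6-ethenyl-2,6-dimethyloxan-2-yl]ethyl}magnesium bromide (not isolated) | C=C[C@]1(C)CC[C@H](O[Si](C)(C)C(C)(C)C)[C@](C)(CC[Mg]Br)O1 | intermediate
25 | chloromagnesium (1S)-1,3-dimethyl-4-oxocyclohex-2-en-1-olate (alkoxide of 23; not isolated) | O=C1CC[C@](C)(O[Mg]Cl)C=C1C | intermediate
26 | conjugate adduct as its C14 bromomagnesium enolate (C14=C15) and C11 chloromagnesium alkoxide (not isolated) | C=C[C@]1(C)CC[C@H](O[Si](C)(C)C(C)(C)C)[C@](C)(CC[C@@H]2C(C)=C(O[Mg]Br)CC[C@]2(C)O[Mg]Cl)O1 | intermediate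
27 | (3R,4S)-3-{2-[(2S,3S,6S)-3-{[tert-butyl(dimethyl)silyl]oxy}-6-ethenyl-2,6-dimethyloxan-2-yl]ethyl}-4-hydroxy-2,2,4-trimethylcyclohexan-1-one | C=C[C@]1(C)CC[C@H](O[Si](C)(C)C(C)(C)C)[C@](C)(CC[C@@H]2C(C)(C)C(=O)CC[C@]2(C)O)O1 | intermediate
28 | (3R,4S)-3-{2-[(2S,3S,6S)-3-{[tert-butyl(dimethyl)silyl]oxy}-6-ethenyl-2,6-dimethyloxan-2-yl]ethyl}-2,2,4-trimethyl-4-[(triethylsilyl)oxy]cyclohexan-1-one | C=C[C@]1(C)CC[C@H](O[Si](C)(C)C(C)(C)C)[C@](C)(CC[C@@H]2C(C)(C)C(=O)CC[C@]2(C)O[Si](CC)(CC)CC)O1 | intermediate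
29 | (1S,3R,4S)-3-{2-[(2S,3S,6S)-3-{[tert-butyl(dimethyl)silyl]oxy}-6-ethenyl-2,6-dimethyloxan-2-yl]ethyl}-2,2,4-trimethyl-4-[(triethylsilyl)oxy]cyclohexan-1-ol (axial C14 alcohol) | C=C[C@]1(C)CC[C@H](O[Si](C)(C)C(C)(C)C)[C@](C)(CC[C@@H]2C(C)(C)[C@@H](O)CC[C@]2(C)O[Si](CC)(CC)CC)O1 | intermediate
30 | tert-butyl{[(2S,3S,6S)-2-{2-[(1R,3R,6S)-3-bromo-2,2,6-trimethyl-6-[(triethylsilyl)oxy]cyclohexyl]ethyl}-6-ethenyl-2,6-dimethyloxan-3-yl]oxy}dimethylsilane | C=C[C@]1(C)CC[C@H](O[Si](C)(C)C(C)(C)C)[C@](C)(CC[C@@H]2C(C)(C)[C@H](Br)CC[C@]2(C)O[Si](CC)(CC)CC)O1 | intermediate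
31 | (1S,2R,4R)-4-bromo-2-{2-[(2S,3S,6S)-6-ethenyl-3-hydroxy-2,6-dimethyloxan-2-yl]ethyl}-1,3,3-trimethylcyclohexan-1-ol | C=C[C@]1(C)CC[C@H](O)[C@](C)(CC[C@@H]2C(C)(C)[C@H](Br)CC[C@]2(C)O)O1 | intermediate
32 | (1S,2R,4R)-4-bromo-2-{2-[(2S,3R,6S)-3-bromo-6-ethenyl-2,6-dimethyloxan-2-yl]ethyl}-1,3,3-trimethylcyclohexan-1-ol (CNP0244533.1) | C=C[C@]1(C)CC[C@@H](Br)[C@](C)(CC[C@@H]2C(C)(C)[C@H](Br)CC[C@]2(C)O)O1 | target

Total step count: 22. Longest linear sequence: 18 steps (steps 1–12 and 17–22, from 2-acetyl-5-methylfuran); the carbocycle branch (steps 13–16) joins at step 17.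

Steps most likely to fail

Step 22. Backside attack of bromide at C6 is slow because the neighbouring C7 is fully substituted and carries the ring oxygen. The oxyphosphonium ion may then live long enough for elimination toward C5, for participation of the ring oxygen with ring contraction, or for attack on the free tertiary hydroxyl at C11. The fallback moves this displacement to the fragment stage, where the ring is small and forcing conditions and repetition are affordable, and carries the bromide through the union. Setting out from bromide 18, halide exchange (NaI, acetone) would give tert-butyl{[(2S,3S,6S)-6-ethenyl-2-(2-iodoethyl)-2,6-dimethyloxan-3-yl]oxy}dimethylsilane F1. Desilylation (HF·pyridine) would give (2S,3S,6S)-6-ethenyl-2-(2-iodoethyl)-2,6-dimethyloxan-3-ol F2. Bromination at C6 with inversion (CBr4, P(n-Oct)3, toluene, 70 °C) would give (2S,3R,6S)-3-bromo-6-ethenyl-2-(2-iodoethyl)-2,6-dimethyloxane F3. Iodine–lithium exchange at the primary carbon only (t-BuLi, Et2O/pentane, −100 °C) would give the alkyllithium F4, and MgBr2·OEt2 the Grignard reagent F5. Addition to alkoxide 25 as in step 17 would give the magnesium enolate F6, and methylation (3R,4S)-3-{2-[(2S,3R,6S)-3-bromo-6-ethenyl-2,6-dimethyloxan-2-yl]ethyl}-4-hydroxy-2,2,4-trimethylcyclohexan-1-one F7. Silylation as in step 18 would give its triethylsilyl ether F8, reduction as in step 19 the axial C14 alcohol F9, and bromination as in step 20 the dibromide triethylsilyl ether F10. HF·pyridine then removes the triethylsilyl group, and the fallback comes back to the route at the target 32.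

Step 17. The magnesium enolate 26 is flanked by the substituted C10 and may be methylated slowly. Proton transfer (loss of regiocontrol and methylation at C13) or O-methylation could then compete, and an alkoxide that directs poorly would let 1,2-addition through. The fallback separates the two events. Setting out from 18 and 23, the conjugate addition is run as before, and enolate 26 is trapped with Me3SiCl/Et3N to give the bis(trimethylsilyl) compound (C14=C15 silyl enol ether and C11 trimethylsilyl ether) F11, which is isolated and purified. MeLi (THF, 0 °C) regenerates the regiodefined lithium enolate F12. MeI/DMPU methylates it at C15 to the C11 trimethylsilyl ether of the ketone F13. K2CO3/MeOH removes the trimethylsilyl group, and the fallback comes back to the route at 27.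

Step 9. Ring closure onto the vinyl group on the fully substituted C7 may be slow, so that cross-metathesis between boronate units and loss of the labile B–O tether compete. The fallback replaces the tether by a directed oxidation. Setting out from divinyl alcohol 12, a hydroxyl-assisted anti-Markovnikov Wacker-type oxidation (PdCl2 (cat.), CuCl, O2, DMF/H2O) is used. Only the alkene next to the carbinol can close the five-membered ring by oxypalladation, so this would give the lactol directly. It makes no new compound (F0) and comes back to the route at 15.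

Further compounds
F1 | step 22 | tert-butyl{[(2S,3S,6S)-6-ethenyl-2-(2-iodoethyl)-2,6-dimethyloxan-3-yl]oxy}dimethylsilane | C=C[C@]1(C)CC[C@H](O[Si](C)(C)C(C)(C)C)[C@](C)(CCI)O1
F2 | step 22 | (2S,3S,6S)-6-ethenyl-2-(2-iodoethyl)-2,6-dimethyloxan-3-ol | C=C[C@]1(C)CC[C@H](O)[C@](C)(CCI)O1
F3 | step 22 | (2S,3R,6S)-3-bromo-6-ethenyl-2-(2-iodoethyl)-2,6-dimethyloxane | C=C[C@]1(C)CC[C@@H](Br)[C@](C)(CCI)O1
F4 | step 22 | {2-[(2S,3R,6S)-3-bromo-6-ethenyl-2,6-dimethyloxan-2-yl]ethyl}lithium | C=C[C@]1(C)CC[C@@H](Br)[C@](C)(CC[Li])O1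
F5 | step 22 | {2-[(2S,3R,6S)-3-bromo-6-ethenyl-2,6-dimethyloxan-2-yl]ethyl}magnesium bromide | C=C[C@]1(C)CC[C@@H](Br)[C@](C)(CC[Mg]Br)O1
F6 | step 22 | conjugate adduct of F5 and 25 as its C14 bromomagnesium enolate and C11 chloromagnesium alkoxide | C=C[C@]1(C)CC[C@@H](Br)[C@](C)(CC[C@@H]2C(C)=C(O[Mg]Br)CC[C@]2(C)O[Mg]Cl)O1
F7 | step 22 | (3R,4S)-3-{2-[(2S,3R,6S)-3-bromo-6-ethenyl-2,6-dimethyloxan-2-yl]ethyl}-4-hydroxy-2,2,4-trimethylcyclohexan-1-one | C=C[C@]1(C)CC[C@@H](Br)[C@](C)(CC[C@@H]2C(C)(C)C(=O)CC[C@]2(C)O)O1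
F8 | step 22 | (3R,4S)-3-{2-[(2S,3R,6S)-3-bromo-6-ethenyl-2,6-dimethyloxan-2-yl]ethyl}-2,2,4-trimethyl-4-[(triethylsilyl)oxy]cyclohexan-1-one | C=C[C@]1(C)CC[C@@H](Br)[C@](C)(CC[C@@H]2C(C)(C)C(=O)CC[C@]2(C)O[Si](CC)(CC)CC)O1
F9 | step 22 | (1S,3R,4S)-3-{2-[(2S,3R,6S)-3-bromo-6-ethenyl-2,6-dimethyloxan-2-yl]ethyl}-2,2,4-trimethyl-4-[(triethylsilyl)oxy]cyclohexan-1-ol | C=C[C@]1(C)CC[C@@H](Br)[C@](C)(CC[C@@H]2C(C)(C)[C@@H](O)CC[C@]2(C)O[Si](CC)(CC)CC)O1
F10 | step 22 | {[(1S,2R,4R)-4-bromo-2-{2-[(2S,3R,6S)-3-bromo-6-ethenyl-2,6-dimethyloxan-2-yl]ethyl}-1,3,3-trimethylcyclohexyl]oxy}triethylsilane | C=C[C@]1(C)CC[C@@H](Br)[C@](C)(CC[C@@H]2C(C)(C)[C@H](Br)CC[C@]2(C)O[Si](CC)(CC)CC)O1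
F11 | step 17 | conjugate adduct as its C14=C15 trimethylsilyl enol ether and C11 trimethylsilyl ether (C6 tert-butyldimethylsilyl ether retained) | C=C[C@]1(C)CC[C@H](O[Si](C)(C)C(C)(C)C)[C@](C)(CC[C@@H]2C(C)=C(O[Si](C)(C)C)CC[C@]2(C)O[Si](C)(C)C)O1
F12 | step 17 | C14 lithium enolate (C14=C15) of the C11 trimethylsilyl ether | C=C[C@]1(C)CC[C@H](O[Si](C)(C)C(C)(C)C)[C@](C)(CC[C@@H]2C(C)=C(O[Li])CC[C@]2(C)O[Si](C)(C)C)O1
F13 | step 17 | (3R,4S)-3-{2-[(2S,3S,6S)-3-{[tert-butyl(dimethyl)silyl]oxy}-6-ethenyl-2,6-dimethyloxan-2-yl]ethyl}-2,2,4-trimethyl-4-[(trimethylsilyl)oxy]cyclohexan-1-one | C=C[C@]1(C)CC[C@H](O[Si](C)(C)C(C)(C)C)[C@](C)(CC[C@@H]2C(C)(C)C(=O)CC[C@]2(C)O[Si](C)(C)C)O1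
F0 | step 9 | none | none
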